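## The problem

The target is a diaryl ether. Ring A is a benzoic acid with four contiguous substituents (C1 carboxyl, C2 methoxy, C3 side chain, C6 aryloxy). Ring B (C1′ ether oxygen, C2′ hydroxyl, C4′ methyl, C6′ hydroxymethyl) hangs on an oxygen that has ortho neighbours on both rings. The ether bond is therefore hindered, and the carboxyl group sits between two ortho oxygen substituents, where an ester would resist hydrolysis and a late electrophilic substitution would not go. The only stereocentre is the (S)-configured secondary benzylic carbinol on C3. Nothing else in the molecule can control it, so it has to be set by a catalyst, most simply by enantioselective reduction of the aryl ketone, and then carried through. This carbinol is para to the aryloxy oxygen and ortho to the methoxy oxygen and ionises easily under acid. Together with the primary benzylic alcohol and the catechol-type phenol of ring B, it rules out strong acid, hydrogenolysis and Lewis-acidic ether cleavage late in the route, and the methyl ether must outlast every deprotection. Ring B must react through the C1′ oxygen only, so the C2′ hydroxyl and the hydroxymethyl group need separate, mildly removable protection. The feature that opens the route is on ring A: the ether oxygen at C6 and the carboxyl carbon at C1 are neighbours, and C1 lies beside the C2 methoxy group. This is the pattern left when an oxygen nucleophile adds to the far carbon of a 3-methoxybenzyne and the anion at the near carbon takes a carbon electrophile.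

## Retrosynthesis

**Protecting groups.** Target 25 is traced back to acid 24 (both alcohols silylated) and then to acid 23 (C2′ oxygen also allylated). An allyl ether is chosen for the phenol because it is inert to fluoride and strong base and falls to a palladium catalyst at room temperature. Silyl ethers are chosen for the two alcohols because fluoride removes them without acid. The forward steps only have to leave the hindered acid, the methyl ether and the carbinol configuration alone.

**Key disconnection.** In 23 the C6–O and C1–CO2H bonds are cut together, giving aryne 22 (released from silyl triflate 13), the aryloxide 21 of phenol 19, and carbon dioxide 20. The neighbouring cuts are less attractive. Coupling 19 with a 6-halo-2-methoxybenzoate would join two hindered partners and leave a di-ortho-substituted ester to hydrolyse. Arylating first and carboxylating later needs an organolithium in the presence of the allyl ether. The three-component cut gives two fragments of similar size that carry no ring A–ring B relationship at all. The forward reaction must add the aryloxide to C6 only and carboxylate the C1 anion before it is protonated.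

**Aryne precursor.** Triflate 13 is traced through phenol 12 to carbamate 11 and, by removal of the C–Si bond, to carbamate 7. The hydrogen to be replaced is the only one lying between the methoxy group and the carbamate oxygen, so a directed ortho-metalation (through 8, 9 and 10) should place silicon there. A secondary N-isopropyl carbamate is preferred to a tertiary one because it can be removed by an amine base in the flask in which the triflate is made.

**Stereocentre and side chain.** Silyl ether 7 comes from alcohol 6, and 6 from ketone 5 by asymmetric transfer hydrogenation. This moves the stereochemical problem to an aryl alkyl ketone, the substrate class on which that reduction is most reliable. Ketone 5 is the carbamate of phenol 4, which comes from racemic carbinol 3 by oxidation, and 3 from aldehyde 1 and Grignard reagent 2. The C–C bond is made first and without stereocontrol; the centre is then erased and reset.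

**Ring B.** Phenol 19 is traced to diol 18 by selective silylation of the primary alcohol, to aldehyde 17 by reduction, to catechol aldehyde 15 by selective allylation through dianion 16, and to 4-methylcatechol 14 by ortho-formylation. The carbon that becomes the hydroxymethyl group is introduced as a formyl group because the formyl group then differentiates the two catechol oxygens.

## Roads not taken

**Alternative 1:** Ring A would be built by a [4+2] cycloaddition of silyl ketene acetal diene A2 (supplying C5, C6, C1, C2 and already carrying the ring B aryloxy group and the ester) with ynone A3 (C3, C4). Aromatisation by loss of the acetal methoxy group would give salicylate A1. The merits are real. All four ring A substituents arrive in one regiodefined step, the reaction type is established, and the carboxyl carbon is in place from the start, so nothing depends on an untested anion capture. In precedent this road is stronger than the chosen one. Its weak points lie around the key step. Diene A2 requires the hindered phenol of ring B to be attached to a vinylic carbon. A1 then needs O-methylation of a chelated phenol, enantioselective reduction of a ketone flanked by that new methoxy group on the most advanced material, and cleavage of a methyl ester with two ortho substituents, which resists saponification and otherwise calls for nucleophilic demethylation next to an aryl methyl ether. Against its better precedent the chosen plan sets an end game of two mild deprotections and a stereocentre fixed early on cheap material.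

**Alternative 2:** Ring A would come from a vinylketene benzannulation. Photochemical Wolff rearrangement of diazo enone A5 gives a vinylketene, which adds to aryloxyacetylene A6; ring opening and 6π closure deliver phenol A4. Regiochemistry is dictated by the mechanism, and the (S)-silyloxy centre rides in from the acyclic precursor. These are clear strengths. The weaknesses are three. An aryl ethynyl ether made from a 2,6-disubstituted phenol is thermally fragile and takes several steps. The diazo enone needs its own synthesis and a photochemical step. A4 has neither the C2 methyl ether nor the C1 carboxyl group, so after methylation the acid must still be introduced by metalation between the two oxygens in the presence of the allyl ether. The chosen plan keeps that operation only in reserve. The benzannulation is the better-precedented ring-forming event, but it postpones the carboxylation problem instead of solving it, and the chosen plan makes both bonds at once.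

**Alternative 3:** Ring B would be made last by a pyrone-to-resorcinol ring transformation. NaOMe opens the 2-pyrone of A8 and the carbanion next to the aryloxy group closes on the ester carbon to give resorcinol A7. The attraction is that the oxygen–ring B connection begins as a simple O-alkylation of a ring A phenol, so no hindered diaryl ether coupling is needed; in this respect it is safer than the chosen plan. It is weaker elsewhere. A7 has two equivalent hydroxyl groups, and one of them must become the hydroxymethyl group. That means a statistical mono-activation, a palladium-catalysed one-carbon homologation and a reduction, all next to the free ring A acid. The fully substituted ring A salicylic acid needed for A8 also requires the same ortho-metalation chemistry as the chosen route. The chosen plan is shorter and more convergent, but it joins the rings through an untested three-component step.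

Key step: step 12

Assumption: metal alkoxides, phenoxides and carboxylates that only await aqueous work-up are treated as the product itself; species generated in a separate operation before the next reagent is added are numbered as intermediates.

## Route

Step 1
Reactants: 1 4-hydroxy-2-methoxybenzaldehyde; 2 isobutylmagnesium bromide
Product: 3 rac-4-(1-hydroxy-3-methylbutyl)-3-methoxyphenol
Conditions: 2 (3.0 equiv), THF, 0 °C → rt; aq. NH4Cl
Reagents that add atoms: isobutylmagnesium bromide (2), CC(C)C[Mg]Br
Why: Grignard addition; the first equivalent forms the bromomagnesium phenoxide and further reagent adds to the formyl group, as is routine for hydroxybenzaldehydes with excess reagent. The carbinol is racemic and is erased in step 2; neutral work-up and direct use avoid ionisation of the electron-rich benzylic alcohol.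

Step 2
Reactants: 3 rac-4-(1-hydroxy-3-methylbutyl)-3-methoxyphenol
Product: 4 1-(4-hydroxy-2-methoxyphenyl)-3-methylbutan-1-one
Conditions: DDQ (1.1 equiv), 1,4-dioxane, rt
Reagents that add atoms: none
Why: Quinone dehydrogenation of a benzylic alcohol; hydride abstraction from the carbinol carbon is assisted by the para hydroxyl and ortho methoxy donors, and the aryl ketone formed is deactivated towards further oxidation.

Step 3
Reactants: 4 1-(4-hydroxy-2-methoxyphenyl)-3-methylbutan-1-one
Product: 5 3-methoxy-4-(3-methylbutanoyl)phenyl N-isopropylcarbamate
Conditions: i-PrNCO (1.5 equiv), Et3N (0.2 equiv), CH2Cl2, rt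
Reagents that add atoms: isopropyl isocyanate, CC(C)N=C=O
Why: Base-catalysed addition of a phenol to an isocyanate (carbamoylation). The secondary carbamate later serves as the ortho-directing group and can be removed with an amine base; it also makes the ketone more electrophilic for step 4.

Step 4
Reactants: 5 3-methoxy-4-(3-methylbutanoyl)phenyl N-isopropylcarbamate
Product: 6 4-[(1S)-1-hydroxy-3-methylbutyl]-3-methoxyphenyl N-isopropylcarbamate
Conditions: RuCl[(S,S)-TsDPEN](p-cymene) (1 mol %), HCO2H/Et3N (5:2), EtOAc, 40 °C
Reagents that add atoms: none
Why: Noyori asymmetric transfer hydrogenation of an aryl alkyl ketone; hydride and proton are delivered from the Ru–H/N–H pair in a six-membered transition state in which the aryl group lies against the p-cymene ligand. The (S,S)-ligand should give the (S)-carbinol as it does with acetophenone, since aryl outranks the alkyl chain in both cases; the buffered acidic medium leaves the carbamate intact.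

Step 5
Reactants: 6 4-[(1S)-1-hydroxy-3-methylbutyl]-3-methoxyphenyl N-isopropylcarbamate
Product: 7 4-[(1S)-1-(tert-butyldimethylsilyloxy)-3-methylbutyl]-3-methoxyphenyl N-isopropylcarbamate
Conditions: TBSCl (1.5 equiv), imidazole (3 equiv), DMF, rt
Reagents that add atoms: tert-butyldimethylsilyl chloride, CC(C)(C)[Si](C)(C)Cl
Why: Imidazole-promoted silylation of a secondary alcohol; the C–O bond is not touched, so the (S) configuration is kept, and the silyl ether removes the acidic O–H before the metalation.

Step 6
Reactants: 7 4-[(1S)-1-(tert-butyldimethylsilyloxy)-3-methylbutyl]-3-methoxyphenyl N-isopropylcarbamate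
Product: 11 4-[(1S)-1-(tert-butyldimethylsilyloxy)-3-methylbutyl]-3-methoxy-2-(trimethylsilyl)phenyl N-isopropylcarbamate, via N-silyl carbamate 8 (not isolated), via aryllithium 9 (not isolated), via N-silyl C-silyl carbamate 10 (not isolated)
Conditions: TBSOTf (1.1 equiv), TMEDA (1.1 equiv), Et2O, 0 °C → rt; n-BuLi (2.2 equiv), TMEDA (2 equiv), −78 °C; TMSCl (3.5 equiv), −78 °C → rt; cold aq. NaHSO4
Reagents that add atoms: trimethylsilyl chloride, C[Si](C)(C)Cl; tert-butyldimethylsilyl triflate, CC(C)(C)[Si](C)(C)OS(=O)(=O)C(F)(F)F (in intermediates 8–10 only)
Why: Directed ortho-metalation; in-flask N-silylation masks the N–H, and the N-silyl carbamate and the methoxy group jointly direct n-BuLi/TMEDA to the single hydrogen between them, which TMSCl then replaces. At −78 °C the carbamoyl group should not migrate, and the acidic work-up removes the N-silyl group only.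

Step 7
Reactants: 11 4-[(1S)-1-(tert-butyldimethylsilyloxy)-3-methylbutyl]-3-methoxy-2-(trimethylsilyl)phenyl N-isopropylcarbamate
Product: 13 4-[(1S)-1-(tert-butyldimethylsilyloxy)-3-methylbutyl]-3-methoxy-2-(trimethylsilyl)phenyl trifluoromethanesulfonate, via silyl phenol 12 (not isolated)
Conditions: DBU (1.5 equiv), Et2NH (1.3 equiv), MeCN, 40 °C; then PhNTf2 (1.5 equiv), rt
Reagents that add atoms: N-phenylbis(trifluoromethanesulfonimide), O=S(=O)(N(c1ccccc1)S(=O)(=O)C(F)(F)F)C(F)(F)F
Why: E1cB cleavage of the secondary aryl carbamate by DBU, with the isocyanate trapped by Et2NH as a urea, followed by O-triflation of the phenoxide in the same flask; this is the established mild route to 2-(trimethylsilyl)aryl triflates and spares the aryl–silicon bond and the silyl ether.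

Step 8
Reactants: 14 4-methylcatechol (4-methylbenzene-1,2-diol)
Product: 15 2,3-dihydroxy-5-methylbenzaldehyde
Conditions: MgCl2 (3 equiv), Et3N (6 equiv), (CH2O)n (6 equiv), MeCN, reflux; 1 M HCl
Reagents that add atoms: paraformaldehyde (as formaldehyde), C=O
Why: Magnesium-mediated ortho-formylation of a phenol (Casnati–Skattebøl formylation); the magnesium phenoxide delivers bound formaldehyde to the ortho carbon and a second formaldehyde oxidises the hydroxymethyl intermediate by hydride transfer. Of the two free ortho positions the one beside the methyl group is the more hindered, so reaction should occur at the other.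

Step 9
Reactants: 15 2,3-dihydroxy-5-methylbenzaldehyde
Product: 17 3-(allyloxy)-2-hydroxy-5-methylbenzaldehyde, via disodium dianion 16 (not isolated)
Conditions: NaH (2.2 equiv), DMSO, rt; allyl bromide (1.0 equiv), rt; 1 M HCl
Reagents that add atoms: allyl bromide, C=CCBr
Why: Williamson etherification of a dianion; the 2-oxide is tied up by conjugation and chelation with the formyl group, so the 3-oxide is the stronger nucleophile and one equivalent of allyl bromide should alkylate it selectively.

Step 10
Reactants: 17 3-(allyloxy)-2-hydroxy-5-methylbenzaldehyde
Product: 18 2-(allyloxy)-6-(hydroxymethyl)-4-methylphenol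
Conditions: NaBH4 (1.0 equiv), MeOH, 0 °C; aq. NH4Cl
Reagents that add atoms: none
Why: Borohydride reduction of an aryl aldehyde; the allyl ether is inert, and neutral work-up avoids acid-induced loss of water from the ortho-hydroxybenzyl alcohol.

Step 11
Reactants: 18 2-(allyloxy)-6-(hydroxymethyl)-4-methylphenol
Product: 19 2-(allyloxy)-4-methyl-6-[(triisopropylsilyloxy)methyl]phenol
Conditions: TIPSCl (1.05 equiv), imidazole (2.2 equiv), DMF, 0 °C → rt
Reagents that add atoms: triisopropylsilyl chloride, CC(C)[Si](Cl)(C(C)C)C(C)C
Why: Selective silylation; the bulky chlorosilane should take the primary alcohol and leave the phenol, which is flanked by two ortho substituents and hydrogen-bonded. Triisopropylsilyl is chosen over tert-butyldimethylsilyl so that the primary silyl ether withstands the fluoride of step 12.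

Step 12
Reactants: 13 4-[(1S)-1-(tert-butyldimethylsilyloxy)-3-methylbutyl]-3-methoxy-2-(trimethylsilyl)phenyl trifluoromethanesulfonate; 19 2-(allyloxy)-4-methyl-6-[(triisopropylsilyloxy)methyl]phenol; 20 carbon dioxide
Product: 23 6-{2-(allyloxy)-4-methyl-6-[(triisopropylsilyloxy)methyl]phenoxy}-3-[(1S)-1-(tert-butyldimethylsilyloxy)-3-methylbutyl]-2-methoxybenzoic acid, via potassium aryloxide 21 (not isolated), via aryne 22 (not isolated)
Conditions: 19 (1.5 equiv), KH (1.45 equiv), THF, 0 °C; then CO2 (1 atm), 18-crown-6 (3 equiv), KF (3 equiv), 13 (1.0 equiv, slow addition), THF, 0 °C → rt; cold 0.5 M HCl to pH 3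
Reagents that add atoms: carbon dioxide (20), O=C=O
Why: Proposed new method: fluoride from KF/18-crown-6 attacks the trimethylsilyl group of 13 and triflate leaves, releasing aryne 22; aryloxide 21 adds to the aryne carbon remote from the methoxy group (C6 of ring A), and the aryl anion left at C1, flanked by the methoxy and aryloxy oxygens, adds to carbon dioxide to give the carboxylate. The closest known reaction types are the three-component coupling of arynes, secondary amines and carbon dioxide to anthranilic acids under the same KF/18-crown-6/THF conditions, the fluoride-mediated O-arylation of phenols by arynes from silyl triflates, and the capture by a carbon electrophile of the aryl anion left after phenoxide addition, as in xanthone formation from arynes and salicylates. No ring closes and no stereocentre is formed; the (S)-silyloxy centre is a spectator. The step needs regioselective addition: inductive withdrawal by the C2 methoxy group and the distortion it imposes on the aryne direct the nucleophile to C6 and the charge to C1, and the bulky 2,6-disubstituted aryloxide reinforces this by avoiding the methoxy-flanked carbon. It also needs carboxylation to outrun protonation, so the aryloxide is pre-formed with KH, leaving no O–H, N–H or HF in the flask, and carbon dioxide is present at one atmosphere from the start. Reversible binding of carbon dioxide to the aryloxide as an aryl carbonate is expected, as carbamate formation is in the amine case, and should only lower the standing concentration of free aryloxide; slow release of the aryne at 0 °C and the excess of 21 keep fluoride and the product carboxylate from competing for the aryne.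

Step 13
Reactants: 23 6-{2-(allyloxy)-4-methyl-6-[(triisopropylsilyloxy)methyl]phenoxy}-3-[(1S)-1-(tert-butyldimethylsilyloxy)-3-methylbutyl]-2-methoxybenzoic acid
Product: 24 3-[(1S)-1-(tert-butyldimethylsilyloxy)-3-methylbutyl]-6-{2-hydroxy-4-methyl-6-[(triisopropylsilyloxy)methyl]phenoxy}-2-methoxybenzoic acid
Conditions: Pd(PPh3)4 (5 mol %), morpholine (10 equiv), THF, rt; aq. citric acid
Reagents that add atoms: none
Why: Tsuji–Trost-type deallylation; zerovalent palladium ionises the aryl allyl ether to a π-allyl complex and the phenoxide, and morpholine takes up the allyl group irreversibly, also returning any allyl ester formed at the carboxylate. Silyl ethers and the methyl ether are inert.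

Step 14
Reactants: 24 3-[(1S)-1-(tert-butyldimethylsilyloxy)-3-methylbutyl]-6-{2-hydroxy-4-methyl-6-[(triisopropylsilyloxy)methyl]phenoxy}-2-methoxybenzoic acid
Product: 25 6-[2-hydroxy-6-(hydroxymethyl)-4-methylphenoxy]-3-[(1S)-1-hydroxy-3-methylbutyl]-2-methoxybenzoic acid (CNP0221397.1)
Conditions: TBAF (6 equiv), THF, 0 → 40 °C; cold dilute HCl to pH 3
Reagents that add atoms: none
Why: Fluoride-induced cleavage of both silyl ethers, driven by the Si–F bond; the medium is basic, so the benzylic C–O bond is not ionised and the (S) configuration should be retained. Acidification is limited to pH 3 at 0 °C for the same reason.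

## Compound list

1 | 4-hydroxy-2-methoxybenzaldehyde | COc1cc(O)ccc1C=O | starting material
2 | isobutylmagnesium bromide | CC(C)C[Mg]Br | starting material
3 | rac-4-(1-hydroxy-3-methylbutyl)-3-methoxyphenol | COc1cc(O)ccc1C(O)CC(C)C | intermediate
4 | 1-(4-hydroxy-2-methoxyphenyl)-3-methylbutan-1-one | COc1cc(O)ccc1C(=O)CC(C)C | intermediate
5 | 3-methoxy-4-(3-methylbutanoyl)phenyl N-isopropylcarbamate | COc1cc(OC(=O)NC(C)C)ccc1C(=O)CC(C)C | intermediate
6 | 4-[(1S)-1-hydroxy-3-methylbutyl]-3-methoxyphenyl N-isopropylcarbamate | COc1cc(OC(=O)NC(C)C)ccc1[C@@H](O)CC(C)C | intermediate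
7 | 4-[(1S)-1-(tert-butyldimethylsilyloxy)-3-methylbutyl]-3-methoxyphenyl N-isopropylcarbamate | COc1cc(OC(=O)NC(C)C)ccc1[C@@H](O[Si](C)(C)C(C)(C)C)CC(C)C | intermediate
8 | N-(tert-butyldimethylsilyl) derivative of carbamate 7 | COc1cc(OC(=O)N(C(C)C)[Si](C)(C)C(C)(C)C)ccc1[C@@H](O[Si](C)(C)C(C)(C)C)CC(C)C | intermediate
9 | 2-lithio derivative of 8 (lithium between the methoxy and carbamate oxygens) | COc1c([Li])c(OC(=O)N(C(C)C)[Si](C)(C)C(C)(C)C)ccc1[C@@H](O[Si](C)(C)C(C)(C)C)CC(C)C | intermediate
10 | 2-(trimethylsilyl) derivative of 8 | COc1c([Si](C)(C)C)c(OC(=O)N(C(C)C)[Si](C)(C)C(C)(C)C)ccc1[C@@H](O[Si](C)(C)C(C)(C)C)CC(C)C | intermediate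
11 | 4-[(1S)-1-(tert-butyldimethylsilyloxy)-3-methylbutyl]-3-methoxy-2-(trimethylsilyl)phenyl N-isopropylcarbamate | COc1c([Si](C)(C)C)c(OC(=O)NC(C)C)ccc1[C@@H](O[Si](C)(C)C(C)(C)C)CC(C)C | intermediate
12 | 4-[(1S)-1-(tert-butyldimethylsilyloxy)-3-methylbutyl]-3-methoxy-2-(trimethylsilyl)phenol | COc1c([Si](C)(C)C)c(O)ccc1[C@@H](O[Si](C)(C)C(C)(C)C)CC(C)C | intermediate
13 | 4-[(1S)-1-(tert-butyldimethylsilyloxy)-3-methylbutyl]-3-methoxy-2-(trimethylsilyl)phenyl trifluoromethanesulfonate | COc1c([Si](C)(C)C)c(OS(=O)(=O)C(F)(F)F)ccc1[C@@H](O[Si](C)(C)C(C)(C)C)CC(C)C | intermediate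
14 | 4-methylcatechol | Cc1ccc(O)c(O)c1 | starting material
15 | 2,3-dihydroxy-5-methylbenzaldehyde | Cc1cc(O)c(O)c(C=O)c1 | intermediate
16 | disodium 3-formyl-5-methylbenzene-1,2-diolate | Cc1cc([O-])c([O-])c(C=O)c1.[Na+].[Na+] | intermediate
17 | 3-(allyloxy)-2-hydroxy-5-methylbenzaldehyde | Cc1cc(OCC=C)c(O)c(C=O)c1 | intermediate
18 | 2-(allyloxy)-6-(hydroxymethyl)-4-methylphenol | Cc1cc(OCC=C)c(O)c(CO)c1 | intermediate
19 | 2-(allyloxy)-4-methyl-6-[(triisopropylsilyloxy)methyl]phenol | Cc1cc(OCC=C)c(O)c(CO[Si](C(C)C)(C(C)C)C(C)C)c1 | intermediate
20 | carbon dioxide | O=C=O | starting material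
21 | potassium 2-(allyloxy)-4-methyl-6-[(triisopropylsilyloxy)methyl]phenolate | Cc1cc(OCC=C)c([O-])c(CO[Si](C(C)C)(C(C)C)C(C)C)c1.[K+] | intermediate
22 | 4-[(1S)-1-(tert-butyldimethylsilyloxy)-3-methylbutyl]-3-methoxy-1,2-didehydrobenzene (aryne) | COC1=C([C@@H](O[Si](C)(C)C(C)(C)C)CC(C)C)C=CC#C1 | intermediate
23 | 6-{2-(allyloxy)-4-methyl-6-[(triisopropylsilyloxy)methyl]phenoxy}-3-[(1S)-1-(tert-butyldimethylsilyloxy)-3-methylbutyl]-2-methoxybenzoic acid | COc1c([C@@H](O[Si](C)(C)C(C)(C)C)CC(C)C)ccc(Oc2c(OCC=C)cc(C)cc2CO[Si](C(C)C)(C(C)C)C(C)C)c1C(=O)O | intermediate
24 | 3-[(1S)-1-(tert-butyldimethylsilyloxy)-3-methylbutyl]-6-{2-hydroxy-4-methyl-6-[(triisopropylsilyloxy)methyl]phenoxy}-2-methoxybenzoic acid | COc1c([C@@H](O[Si](C)(C)C(C)(C)C)CC(C)C)ccc(Oc2c(O)cc(C)cc2CO[Si](C(C)C)(C(C)C)C(C)C)c1C(=O)O | intermediate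
25 | 6-[2-hydroxy-6-(hydroxymethyl)-4-methylphenoxy]-3-[(1S)-1-hydroxy-3-methylbutyl]-2-methoxybenzoic acid | COc1c([C@@H](O)CC(C)C)ccc(Oc2c(O)cc(C)cc2CO)c1C(=O)O | target

## Step count and least certain steps

Total: 14 steps. Longest linear sequence: 10 steps (steps 1–7, 12, 13, 14); ring B takes steps 8–11.

**Step 12 (key step).** Two processes are most likely to interfere. The first is diversion of the aryloxide by carbon dioxide before it meets the aryne: addition through the carbonate oxygen followed by acyl transfer would give an ester-linked product. The second is protonation of the C1 anion by adventitious water, giving the ether without the carboxyl group. The fallback sets out from 13 and 19 and returns at 24, using known reactions only. Fluoride-mediated O-arylation without carbon dioxide (CsF, MeCN, rt; the free phenol supplies the proton) should give tert-butyl{(1S)-1-[4-{2-(allyloxy)-4-methyl-6-[(triisopropylsilyloxy)methyl]phenoxy}-2-methoxyphenyl]-3-methylbutoxy}dimethylsilane F1, which has hydrogen at C1. Deallylation with Pd(PPh3)4 and morpholine should then give 2-{4-[(1S)-1-(tert-butyldimethylsilyloxy)-3-methylbutyl]-3-methoxyphenoxy}-5-methyl-3-[(triisopropylsilyloxy)methyl]phenol F2. Double deprotonation (n-BuLi, 2.3 equiv, TMEDA, THF, −78 → 0 °C) should lithiate the ring A carbon flanked by the methoxy and aryloxy oxygens, while the lithium phenoxide deactivates ring B and no allyl ether remains to be attacked. Quenching with carbon dioxide and mild acid should give 24.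

**Step 6.** The likely failure is incomplete or misdirected metalation. The N-silylated secondary carbamate is a weaker and more fragile director than a tertiary one; if the N-silyl group is lost, the exposed N–H is deprotonated and the carbamate fragments to aryloxide and isocyanate. The side chain beside the methoxy group may also slow metalation at the flanked position in favour of the other ortho position. The fallback sets out from 7 and returns at 12. Cleavage of the carbamate (DBU, Et2NH, MeCN, 40 °C) should give 4-[(1S)-1-(tert-butyldimethylsilyloxy)-3-methylbutyl]-3-methoxyphenol F3. Carbamoylation (NaH, ClC(O)NEt2, THF) should give 4-[(1S)-1-(tert-butyldimethylsilyloxy)-3-methylbutyl]-3-methoxyphenyl N,N-diethylcarbamate F4, which carries the strongest oxygen-based director. Metalation with s-BuLi/TMEDA in THF at −78 °C and a TMSCl quench should give 4-[(1S)-1-(tert-butyldimethylsilyloxy)-3-methylbutyl]-3-methoxy-2-(trimethylsilyl)phenyl N,N-diethylcarbamate F5. Reductive cleavage with Cp2Zr(H)Cl in THF should give phenol 12, which is then triflated with PhNTf2 and base to 13.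

**Step 8.** The likely failure is poor conversion or formylation at the wrong ortho carbon, because the catecholate chelates magnesium and both ortho positions are activated. The fallback sets out from 14 and returns at 15. Bis-protection (MOMCl, i-Pr2NEt, CH2Cl2) should give 1,2-bis(methoxymethoxy)-4-methylbenzene F6. Directed ortho-lithiation at the unhindered ortho position (n-BuLi, TMEDA, THF, 0 °C) and a DMF quench should give 2,3-bis(methoxymethoxy)-5-methylbenzaldehyde F7. Acetal cleavage (HCl, MeOH, 50 °C) should give 15.

**Step 1.** The likely failure is sluggish addition to the deactivated phenoxide aldehyde, with competing transfer of a β-hydride from the isobutyl reagent, and loss of water from the product on handling. The fallback sets out from 1 and returns at 4. Silylation (TBSCl, imidazole, DMF) should give 4-(tert-butyldimethylsilyloxy)-2-methoxybenzaldehyde F8. Addition of 2 (THF, −78 °C) should give rac-1-[4-(tert-butyldimethylsilyloxy)-2-methoxyphenyl]-3-methylbutan-1-ol F9. Dess–Martin oxidation should give 1-[4-(tert-butyldimethylsilyloxy)-2-methoxyphenyl]-3-methylbutan-1-one F10, and TBAF in THF at 0 °C should release 4.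

**Step 4.** The likely failure is reduced facial selectivity, because the ortho methoxy group twists the aryl ring out of the carbonyl plane and weakens the aryl/alkyl discrimination of the catalyst. The fallback sets out from 5 and returns at 6: Corey–Bakshi–Shibata reduction with (R)-2-methyl-CBS-oxazaborolidine and BH3·SMe2 in THF at −20 °C, in which the aryl group acts as the large substituent and the (S)-carbinol is again expected. No compound beyond those of the route is made (entry F0).

## Further compounds

F1 | step 12 | tert-butyl{(1S)-1-[4-{2-(allyloxy)-4-methyl-6-[(triisopropylsilyloxy)methyl]phenoxy}-2-methoxyphenyl]-3-methylbutoxy}dimethylsilane | COc1cc(Oc2c(OCC=C)cc(C)cc2CO[Si](C(C)C)(C(C)C)C(C)C)ccc1[C@@H](O[Si](C)(C)C(C)(C)C)CC(C)C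
F2 | step 12 | 2-{4-[(1S)-1-(tert-butyldimethylsilyloxy)-3-methylbutyl]-3-methoxyphenoxy}-5-methyl-3-[(triisopropylsilyloxy)methyl]phenol | COc1cc(Oc2c(O)cc(C)cc2CO[Si](C(C)C)(C(C)C)C(C)C)ccc1[C@@H](O[Si](C)(C)C(C)(C)C)CC(C)C
F3 | step 6 | 4-[(1S)-1-(tert-butyldimethylsilyloxy)-3-methylbutyl]-3-methoxyphenol | COc1cc(O)ccc1[C@@H](O[Si](C)(C)C(C)(C)C)CC(C)C
F4 | step 6 | 4-[(1S)-1-(tert-butyldimethylsilyloxy)-3-methylbutyl]-3-methoxyphenyl N,N-diethylcarbamate | COc1cc(OC(=O)N(CC)CC)ccc1[C@@H](O[Si](C)(C)C(C)(C)C)CC(C)C
F5 | step 6 | 4-[(1S)-1-(tert-butyldimethylsilyloxy)-3-methylbutyl]-3-methoxy-2-(trimethylsilyl)phenyl N,N-diethylcarbamate | COc1c([Si](C)(C)C)c(OC(=O)N(CC)CC)ccc1[C@@H](O[Si](C)(C)C(C)(C)C)CC(C)C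
F6 | step 8 | 1,2-bis(methoxymethoxy)-4-methylbenzene | Cc1ccc(OCOC)c(OCOC)c1
F7 | step 8 | 2,3-bis(methoxymethoxy)-5-methylbenzaldehyde | Cc1cc(OCOC)c(OCOC)c(C=O)c1
F8 | step 1 | 4-(tert-butyldimethylsilyloxy)-2-methoxybenzaldehyde | COc1cc(O[Si](C)(C)C(C)(C)C)ccc1C=O
F9 | step 1 | rac-1-[4-(tert-butyldimethylsilyloxy)-2-methoxyphenyl]-3-methylbutan-1-ol | COc1cc(O[Si](C)(C)C(C)(C)C)ccc1C(O)CC(C)C
F10 | step 1 | 1-[4-(tert-butyldimethylsilyloxy)-2-methoxyphenyl]-3-methylbutan-1-one | COc1cc(O[Si](C)(C)C(C)(C)C)ccc1C(=O)CC(C)C
F0 | step 4 | none | none
A1 | alternative 1 | methyl 6-{2-(allyloxy)-6-[(tert-butyldimethylsilyloxy)methyl]-4-methylphenoxy}-2-hydroxy-3-(3-methylbutanoyl)benzoate | COC(=O)c1c(O)c(C(=O)CC(C)C)ccc1Oc1c(OCC=C)cc(C)cc1CO[Si](C)(C)C(C)(C)C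
A2 | alternative 1 | methyl 3-{2-(allyloxy)-6-[(tert-butyldimethylsilyloxy)methyl]-4-methylphenoxy}-2-[methoxy(trimethylsilyloxy)methylidene]but-3-enoate | C=C(Oc1c(OCC=C)cc(C)cc1CO[Si](C)(C)C(C)(C)C)C(C(=O)OC)=C(OC)O[Si](C)(C)C
A3 | alternative 1 | 5-methylhex-1-yn-3-one | C#CC(=O)CC(C)C
A4 | alternative 2 | 5-{2-(allyloxy)-6-[(tert-butyldimethylsilyloxy)methyl]-4-methylphenoxy}-2-[(1S)-1-(tert-butyldimethylsilyloxy)-3-methylbutyl]phenol | Oc1cc(Oc2c(OCC=C)cc(C)cc2CO[Si](C)(C)C(C)(C)C)ccc1[C@@H](O[Si](C)(C)C(C)(C)C)CC(C)C
A5 | alternative 2 | (S,E)-5-(tert-butyldimethylsilyloxy)-1-diazo-7-methyloct-3-en-2-one | [N-]=[N+]=CC(=O)/C=C/[C@@H](O[Si](C)(C)C(C)(C)C)CC(C)C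
A6 | alternative 2 | 1-(allyloxy)-3-[(tert-butyldimethylsilyloxy)methyl]-2-(ethynyloxy)-5-methylbenzene | C#COc1c(OCC=C)cc(C)cc1CO[Si](C)(C)C(C)(C)C
A7 | alternative 3 | 3-[(1S)-1-(tert-butyldimethylsilyloxy)-3-methylbutyl]-6-(2,6-dihydroxy-4-methylphenoxy)-2-methoxybenzoic acid | COc1c([C@@H](O[Si](C)(C)C(C)(C)C)CC(C)C)ccc(Oc2c(O)cc(C)cc2O)c1C(=O)O
A8 | alternative 3 | 3-[(1S)-1-(tert-butyldimethylsilyloxy)-3-methylbutyl]-2-methoxy-6-[(4-methyl-2-oxo-2H-pyran-6-yl)methoxy]benzoic acid | COc1c([C@@H](O[Si](C)(C)C(C)(C)C)CC(C)C)ccc(OCc2cc(C)cc(=O)o2)c1C(=O)O
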